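**Plan**
- Retrosynthesis (germacrane numbering: ring A = ten-membered carbocycle C1–C10, ring B = lactone O–C6–C7–C11–C12): remove the isobutyrate, reveal C9=O from a C9 methylene and C11=CH2 from the lactone CH2, then cut the C5–C6 bond and the lactone O6–C12 bond together, then the C7–C8 bond.
- Enabling feature: C5 and C6 are adjacent oxygen-bearing ring A carbons (acylated O5, lactone O6), i.e. a masked 1,2-diol, and the lactone carbonyl C12 lies γ to O6. Pinacol coupling of a C5/C6 dialdehyde therefore closes ring A, and the C6 alkoxide closes ring B on a C12 ester, leaving O5 free for acylation.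
- Forward: (S)-citronellal supplies C8–C10, C1–C5, C14 and C15 with no C–C bond formation in that chain; an aldol adds C6, C7, C11, C12; ring A then ring B form in the key step; C13 is added last.
- Stereochemistry: C10 from the chiral pool; C4 from Sharpless epoxidation and hydride opening; C7 and C8 from an oxazolidinone syn-aldol; C5 and C6 from substrate control in the key step.
- C9=O is carried as an exocyclic methylene and C11=CH2 as a Mannich base, so that no ketone or acrylate meets SmI2 and no acrylate meets ozone.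

Key step: step 13

Remark: germacrane numbering is used for all intermediates, and (S)-citronellal is taken as commercial in high enantiomeric purity.

**Step 1**
Reactants: 1 (S)-citronellal
Product: 2 (6S)-8,8-dimethoxy-2,6-dimethyloct-2-ene
Conditions: HC(OMe)3, MeOH, PPTS (cat.), rt
Reagents that add atoms: trimethyl orthoformate, COC(OC)OC; methanol, CO
Why: Acid-catalysed acetalisation with orthoformate as water scavenger protects the C8 aldehyde for the oxidative and hydride steps that follow, and C10 is untouched.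

**Step 2**
Reactants: 2 (6S)-8,8-dimethoxy-2,6-dimethyloct-2-ene
Product: 3 (2E,6S)-8,8-dimethoxy-2,6-dimethyloct-2-en-1-ol
Conditions: SeO2 (0.3 equiv), anhydrous t-BuOOH (3 equiv), CH2Cl2, 0 °C to rt
Reagents that add atoms: tert-butyl hydroperoxide, CC(C)(C)OO (oxygen relayed through selenium dioxide, O=[Se]=O)
Why: Catalytic selenium dioxide allylic oxidation (ene reaction then [2,3]-shift) of a gem-dimethyl trisubstituted olefin is selective for the (E)-methyl group and should give the (E)-allylic alcohol that carries C5.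

**Step 3**
Reactants: 3 (2E,6S)-8,8-dimethoxy-2,6-dimethyloct-2-en-1-ol
Product: 4 [(2S,3S)-3-[(3S)-5,5-dimethoxy-3-methylpentyl]-2-methyloxiran-2-yl]methanol
Conditions: Ti(OiPr)4 (10 mol %), L-(+)-diethyl tartrate (12 mol %), t-BuOOH, 4 Å sieves, CH2Cl2, −20 °C
Reagents that add atoms: tert-butyl hydroperoxide, CC(C)(C)OO
Why: Sharpless asymmetric epoxidation of the (E)-2-methyl allylic alcohol with the L-(+)-tartrate should give the (2S,3S)-epoxide under reagent control, which fixes the C4–O bond of the future tertiary carbinol.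

**Step 4**
Reactants: 4 epoxy alcohol
Product: 5 (2R,6S)-8,8-dimethoxy-2,6-dimethyloctane-1,2-diol
Conditions: LiAlH4, THF, 0 °C to rt; aqueous NaOH work-up
Reagents that add atoms: none
Why: Hydride opens the 2,3-epoxy alcohol at the less hindered secondary carbon (C3), so the C4–O bond set in step 3 is kept and becomes the (4R) tertiary alcohol; the acetal is inert.

**Step 5**
Reactants: 5 (2R,6S)-8,8-dimethoxy-2,6-dimethyloctane-1,2-diol
Product: 8 (3S,7R)-3,7-dimethyl-7,8-bis(triethylsilyloxy)octanal, via bis-silyl dimethyl acetal 6 (not isolated), via lutidinium methoxyalkyl triflate 7 (not isolated)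
Conditions: TESOTf (4.5 equiv), 2,6-lutidine (6 equiv), CH2Cl2, −78 to 0 °C; then H2O
Reagents that add atoms: triethylsilyl triflate, CC[Si](CC)(CC)OS(=O)(=O)C(F)(F)F; water, O
Why: The silyl triflate/pyridine base pair silylates both hydroxyls and converts the dimethyl acetal into a pyridinium N,O-acetal that water hydrolyses to the aldehyde without loss of silyl ethers (silyl triflate-mediated acetal cleavage), so protection and aldehyde release take one step.

**Step 6**
Reactants: 8 (3S,7R)-3,7-dimethyl-7,8-bis(triethylsilyloxy)octanal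
Product: 10 (3S,7R)-3,7-dimethyl-2-methylidene-7,8-bis(triethylsilyloxy)octanal, via aldehyde Mannich base 9 (not isolated)
Conditions: CH2=NMe2+ I− (Eschenmoser's salt, 2 equiv), Et3N, CH2Cl2, rt
Reagents that add atoms: N,N-dimethylmethylideneammonium iodide, C=[N+](C)C.[I-]
Why: Mannich reaction at C9 followed by loss of dimethylamine gives the 2-methylene aldehyde; the exocyclic methylene is a ketone surrogate without a stereocentre, and C10 is not enolisable under these conditions.

**Step 7**
Reactants: 11 (4S)-4-benzyl-1,3-oxazolidin-2-one; 12 methyl 4-chloro-4-oxobutanoate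
Product: 13 methyl 4-[(4S)-4-benzyl-2-oxo-1,3-oxazolidin-3-yl]-4-oxobutanoate
Conditions: Et3N, DMAP (cat.), CH2Cl2, 0 °C to rt
Reagents that add atoms: none
Why: DMAP-catalysed N-acylation of the oxazolidinone gives the aldol donor that carries C6, C7, C11 and C12.

**Step 8**
Reactants: 13 succinate imide; 10 2-methylene aldehyde
Product: 16 methyl (3S,4S,6S,10R)-3-{[(4S)-4-benzyl-2-oxo-1,3-oxazolidin-3-yl]carbonyl}-4-hydroxy-6,10-dimethyl-5-methylidene-10,11-bis(triethylsilyloxy)undecanoate, via Z dibutylboron enolate 14 (not isolated), via dibutylboron aldolate 15 (not isolated)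
Conditions: Bu2BOTf, iPr2NEt, CH2Cl2, 0 °C; 10, −78 to 0 °C; then pH 7 buffer, MeOH, H2O2, 0 °C
Reagents that add atoms: none
Why: Evans syn-aldol: the (Z)-boron enolate, formed at C7 next to the imide and not next to the ester, adds to the enal through a chair Zimmerman–Traxler transition state on the face away from the benzyl group, which should set 7S and 8S under auxiliary control.

**Step 9**
Reactants: 16 aldol adduct
Product: 17 methyl (3S,4S,6S,10R)-3-{[(4S)-4-benzyl-2-oxo-1,3-oxazolidin-3-yl]carbonyl}-6,10-dimethyl-5-methylidene-4,10,11-tris(triethylsilyloxy)undecanoate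
Conditions: TESOTf, 2,6-lutidine, CH2Cl2, −78 °C
Reagents that add atoms: triethylsilyl triflate, CC[Si](CC)(CC)OS(=O)(=O)C(F)(F)F
Why: Silylation of O8 prevents lactonisation of O8 onto the C12 ester and matches the protecting group at O4 for joint removal at the end.

**Step 10**
Reactants: 17 silylated imide
Product: 18 methyl (3S,4S,6S,10R)-3-[(ethylsulfanyl)carbonyl]-6,10-dimethyl-5-methylidene-4,10,11-tris(triethylsilyloxy)undecanoate
Conditions: EtSH, n-BuLi, THF, 0 °C
Reagents that add atoms: ethanethiol, CCS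
Why: Lithium ethanethiolate cleaves the hindered silyloxy imide at the exocyclic carbonyl (thiolate transacylation) and frees the auxiliary, while the less electrophilic methyl ester is left alone.

**Step 11**
Reactants: 18 thioester
Product: 19 methyl (3S,4S,6S,10R)-3-[(ethylsulfanyl)carbonyl]-6,10-dimethyl-5-methylidene-11-oxo-4,10-bis(triethylsilyloxy)undecanoate
Conditions: (COCl)2, DMSO, CH2Cl2, −78 to −40 °C; Et3N, −78 to 0 °C
Reagents that add atoms: none
Why: Under Swern conditions a primary triethylsilyl ether is cleaved and oxidised directly to the aldehyde while secondary and tertiary ones survive, which unveils the non-enolisable C5 aldehyde in one operation.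

**Step 12**
Reactants: 19 thioester aldehyde
Product: 20 methyl (3S,4S,6S,10R)-3-formyl-6,10-dimethyl-5-methylidene-11-oxo-4,10-bis(triethylsilyloxy)undecanoate
Conditions: Et3SiH, Pd/C (10 %), acetone, rt; used at once
Reagents that add atoms: none
Why: Fukuyama reduction (palladium-catalysed silane reduction of a thioester) gives the C6 aldehyde under neutral conditions that should spare the methyl ester, the C5 aldehyde and the hindered 1,1-disubstituted olefin and not epimerise C7.

**Step 13**
Reactants: 20 C5/C6 dialdehyde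
Product: 22 5-hydroxy-9-methylidene-4,8-bis(triethylsilyloxy)-13-norgermacran-12,6-olide, via ring A diol methyl ester samarium alkoxide 21 (not isolated)
Conditions: SmI2 (5 equiv, 0.05 M in THF), syringe-pump addition of 20 over 8 h to about 2 mM, rt; then aq. potassium sodium tartrate
Reagents that add atoms: none
Why: Two single-electron transfers from SmI2 turn the C5 and C6 aldehydes into samarium-bound ketyls that couple to form the C5–C6 bond, and the C6 alkoxide then attacks the C12 methyl ester while the C5 alkoxide stays free for step 15. The closest known reaction type is the intramolecular pinacol coupling of dialdehydes to medium- and large-ring 1,2-diols with low-valent samarium or titanium, followed by the spontaneous lactonisation seen when a samarium γ-alkoxide faces a methyl ester. Ring A closes by ten-membered ketyl–ketyl C–C coupling, helped by the sp2 C9 and the quaternary C4, which lower transannular strain, and ring B closes by 5-exo-trig acyl substitution at C12, faster than the 6-exo alternative from O5. C5 is set by C4 (polar Felkin–Anh: the bulky, non-chelating tertiary silyloxy group anti to the new bond, approach past the C15 methyl, giving 5S) and C6 by C7 (Felkin–Anh: the C8 branch anti, approach past H7, giving 6R); both preferences lead to the same threo, ring-trans diol, which is also the one expected when C4–C5–C6–C7 is antiperiplanar and both oxygens bridge one trivalent samarium. The step needs chemoselectivity for the two aldehydes, secured because no ketone or acrylate is present (C9 is an unactivated methylene, C13 is not yet installed, and esters and silyl ethers are inert to SmI2 in THF without additives), and it needs ring closure over oligomerisation, secured by slow addition of 20 to excess reagent.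

**Step 14**
Reactants: 22 hydroxy lactone
Product: 24 (11S)-13-(dimethylamino)-5-hydroxy-9-methylidene-4,8-bis(triethylsilyloxy)germacran-12,6-olide, via dilithium alkoxide enolate 23 (not isolated)
Conditions: LiN(iPr)2 (2.3 equiv), THF, −78 °C; CH2=NMe2+ I−, −78 to −20 °C; H2O
Reagents that add atoms: N,N-dimethylmethylideneammonium iodide, C=[N+](C)C.[I-]
Why: The alkoxide/lactone enolate is C-alkylated by the iminium salt (Mannich reaction) on the face opposite the C7–C8 bond, which stores C13 as a saturated amine; the C11 configuration is erased later.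

**Step 15**
Reactants: 24 lactone Mannich base
Product: 25 (11S)-13-(dimethylamino)-9-methylidene-5-(2-methylpropanoyloxy)-4,8-bis(triethylsilyloxy)germacran-12,6-olide
Conditions: (iPrCO)2O, Et3N, DMAP, CH2Cl2, rt
Reagents that add atoms: isobutyric anhydride, CC(C)C(=O)OC(=O)C(C)C
Why: DMAP-catalysed acylation esterifies the only free hydroxyl (O5); the tertiary amine and the silyl ethers are inert.

**Step 16**
Reactants: 25 isobutyrate Mannich base
Product: 29 5-(2-methylpropanoyloxy)-9-oxo-4,8-bis(triethylsilyloxy)germacr-11(13)-en-12,6-olide, via trimethylammonium triflate 26 (not isolated), via C9 ozonide 27 (not isolated), via 9-oxo ammonium triflate 28 (not isolated)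
Conditions: MeOTf (1.05 equiv), CH2Cl2, 0 °C; O3, −78 °C; PPh3, −78 °C to rt; then sat. aq. NaHCO3, rt
Reagents that add atoms: ozone, [O-][O+]=O
Why: Quaternisation makes the amine inert to ozone, so ozonolysis cleaves the only olefin present (C9=CH2) to the ketone before any acrylate exists, and mild base then causes E1cB loss of trimethylamine (elimination of a quaternised Mannich base) to give the α-methylene lactone without epimerising C8 or C10.

**Step 17**
Reactants: 29 bis-silyl ether
Product: 30 (4R,5S,6R,7S,8S,10S)-4,8-dihydroxy-5-(2-methylpropanoyloxy)-9-oxogermacr-11(13)-en-12,6-olide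
Conditions: HF·pyridine, pyridine, THF, 0 °C to rt
Reagents that add atoms: none
Why: Buffered fluoride removes the secondary (O8) and tertiary (O4) triethylsilyl ethers under conditions that should leave the acyloin, the isobutyrate and the α-methylene lactone intact.

**Compound list**
1 | (S)-citronellal, (3S)-3,7-dimethyloct-6-enal | O=CC[C@@H](C)CCC=C(C)C | starting material
2 | (6S)-8,8-dimethoxy-2,6-dimethyloct-2-ene | COC(OC)C[C@@H](C)CCC=C(C)C | intermediate
3 | (2E,6S)-8,8-dimethoxy-2,6-dimethyloct-2-en-1-ol | COC(OC)C[C@@H](C)CC/C=C(\C)CO | intermediate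
4 | [(2S,3S)-3-[(3S)-5,5-dimethoxy-3-methylpentyl]-2-methyloxiran-2-yl]methanol | COC(OC)C[C@@H](C)CC[C@@H]1O[C@@]1(C)CO | intermediate
5 | (2R,6S)-8,8-dimethoxy-2,6-dimethyloctane-1,2-diol | COC(OC)C[C@@H](C)CCC[C@@](C)(O)CO | intermediate
6 | (2R,6S)-8,8-dimethoxy-2,6-dimethyl-1,2-bis(triethylsilyloxy)octane (in flask) | COC(OC)C[C@@H](C)CCC[C@@](C)(O[Si](CC)(CC)CC)CO[Si](CC)(CC)CC | intermediate
7 | 1-[(3S,7R)-1-methoxy-3,7-dimethyl-7,8-bis(triethylsilyloxy)octyl]-2,6-dimethylpyridinium triflate (in flask, both C1 epimers) | COC(C[C@@H](C)CCC[C@@](C)(O[Si](CC)(CC)CC)CO[Si](CC)(CC)CC)[n+]1c(C)cccc1C.[O-]S(=O)(=O)C(F)(F)F | intermediate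
8 | (3S,7R)-3,7-dimethyl-7,8-bis(triethylsilyloxy)octanal | O=CC[C@@H](C)CCC[C@@](C)(O[Si](CC)(CC)CC)CO[Si](CC)(CC)CC | intermediate
9 | (3S,7R)-2-[(dimethylamino)methyl]-3,7-dimethyl-7,8-bis(triethylsilyloxy)octanal (in flask, both C2 epimers) | O=CC(CN(C)C)[C@@H](C)CCC[C@@](C)(O[Si](CC)(CC)CC)CO[Si](CC)(CC)CC | intermediate
10 | (3S,7R)-3,7-dimethyl-2-methylidene-7,8-bis(triethylsilyloxy)octanal | O=CC(=C)[C@@H](C)CCC[C@@](C)(O[Si](CC)(CC)CC)CO[Si](CC)(CC)CC | intermediate
11 | (4S)-4-benzyl-1,3-oxazolidin-2-one | O=C1N[C@@H](Cc2ccccc2)CO1 | starting material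
12 | methyl 4-chloro-4-oxobutanoate | COC(=O)CCC(Cl)=O | starting material
13 | methyl 4-[(4S)-4-benzyl-2-oxo-1,3-oxazolidin-3-yl]-4-oxobutanoate | COC(=O)CCC(=O)N1[C@@H](Cc2ccccc2)COC1=O | intermediate
14 | (Z)-dibutylboron enolate of 13 (in flask) | COC(=O)C/C=C(\OB(CCCC)CCCC)N1[C@@H](Cc2ccccc2)COC1=O | intermediate
15 | O8-dibutylboron aldolate of 16 (in flask) | COC(=O)C[C@@H]([C@H](OB(CCCC)CCCC)C(=C)[C@@H](C)CCC[C@@](C)(O[Si](CC)(CC)CC)CO[Si](CC)(CC)CC)C(=O)N1[C@@H](Cc2ccccc2)COC1=O | intermediate
16 | methyl (3S,4S,6S,10R)-3-{[(4S)-4-benzyl-2-oxo-1,3-oxazolidin-3-yl]carbonyl}-4-hydroxy-6,10-dimethyl-5-methylidene-10,11-bis(triethylsilyloxy)undecanoate | COC(=O)C[C@@H]([C@H](O)C(=C)[C@@H](C)CCC[C@@](C)(O[Si](CC)(CC)CC)CO[Si](CC)(CC)CC)C(=O)N1[C@@H](Cc2ccccc2)COC1=O | intermediate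
17 | methyl (3S,4S,6S,10R)-3-{[(4S)-4-benzyl-2-oxo-1,3-oxazolidin-3-yl]carbonyl}-6,10-dimethyl-5-methylidene-4,10,11-tris(triethylsilyloxy)undecanoate | COC(=O)C[C@@H]([C@H](O[Si](CC)(CC)CC)C(=C)[C@@H](C)CCC[C@@](C)(O[Si](CC)(CC)CC)CO[Si](CC)(CC)CC)C(=O)N1[C@@H](Cc2ccccc2)COC1=O | intermediate
18 | methyl (3S,4S,6S,10R)-3-[(ethylsulfanyl)carbonyl]-6,10-dimethyl-5-methylidene-4,10,11-tris(triethylsilyloxy)undecanoate | COC(=O)C[C@@H]([C@H](O[Si](CC)(CC)CC)C(=C)[C@@H](C)CCC[C@@](C)(O[Si](CC)(CC)CC)CO[Si](CC)(CC)CC)C(=O)SCC | intermediate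
19 | methyl (3S,4S,6S,10R)-3-[(ethylsulfanyl)carbonyl]-6,10-dimethyl-5-methylidene-11-oxo-4,10-bis(triethylsilyloxy)undecanoate | COC(=O)C[C@@H]([C@H](O[Si](CC)(CC)CC)C(=C)[C@@H](C)CCC[C@@](C)(O[Si](CC)(CC)CC)C=O)C(=O)SCC | intermediate
20 | methyl (3S,4S,6S,10R)-3-formyl-6,10-dimethyl-5-methylidene-11-oxo-4,10-bis(triethylsilyloxy)undecanoate (C5/C6 dialdehyde) | COC(=O)C[C@@H]([C@H](O[Si](CC)(CC)CC)C(=C)[C@@H](C)CCC[C@@](C)(O[Si](CC)(CC)CC)C=O)C=O | intermediate
21 | methyl 5,6-dihydroxy-9-methylidene-4,8-bis(triethylsilyloxy)-13-norgermacran-12-oate, in the flask as its samarium alkoxide (stereocentres as in the target) | COC(=O)C[C@H]([C@H]1O)[C@H](O[Si](CC)(CC)CC)C(=C)[C@@H](C)CCC[C@@](C)(O[Si](CC)(CC)CC)[C@H]1O | intermediate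
22 | 5-hydroxy-9-methylidene-4,8-bis(triethylsilyloxy)-13-norgermacran-12,6-olide (6,7-trans lactone; C4, C5, C6, C7, C8, C10 as in the target) | O=C1O[C@@H]2[C@@H](C1)[C@H](O[Si](CC)(CC)CC)C(=C)[C@@H](C)CCC[C@@](C)(O[Si](CC)(CC)CC)[C@H]2O | intermediate
23 | dilithium O5-alkoxide/lactone enolate of 22 (in flask) | [Li]OC1=C[C@@H]([C@H](O[Si](CC)(CC)CC)C(=C)[C@@H](C)CCC[C@@](C)(O[Si](CC)(CC)CC)[C@H]2O[Li])[C@H]2O1 | intermediate
24 | (11S)-13-(dimethylamino)-5-hydroxy-9-methylidene-4,8-bis(triethylsilyloxy)germacran-12,6-olide | CN(C)C[C@H]1C(=O)O[C@@H]2[C@@H]1[C@H](O[Si](CC)(CC)CC)C(=C)[C@@H](C)CCC[C@@](C)(O[Si](CC)(CC)CC)[C@H]2O | intermediate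
25 | (11S)-13-(dimethylamino)-9-methylidene-5-(2-methylpropanoyloxy)-4,8-bis(triethylsilyloxy)germacran-12,6-olide | CN(C)C[C@H]1C(=O)O[C@@H]2[C@@H]1[C@H](O[Si](CC)(CC)CC)C(=C)[C@@H](C)CCC[C@@](C)(O[Si](CC)(CC)CC)[C@H]2OC(=O)C(C)C | intermediate
26 | N-methyl ammonium triflate of 25 (in flask) | C[N+](C)(C)C[C@H]1C(=O)O[C@@H]2[C@@H]1[C@H](O[Si](CC)(CC)CC)C(=C)[C@@H](C)CCC[C@@](C)(O[Si](CC)(CC)CC)[C@H]2OC(=O)C(C)C.[O-]S(=O)(=O)C(F)(F)F | intermediate
27 | C9 spiro-1,2,4-trioxolane (ozonide) of 26 (in flask, C9 unassigned) | C[N+](C)(C)C[C@H]1C(=O)O[C@@H]2[C@@H]1[C@H](O[Si](CC)(CC)CC)C3(OOCO3)[C@@H](C)CCC[C@@](C)(O[Si](CC)(CC)CC)[C@H]2OC(=O)C(C)C.[O-]S(=O)(=O)C(F)(F)F | intermediate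
28 | 9-oxo trimethylammonium triflate (in flask) | C[N+](C)(C)C[C@H]1C(=O)O[C@@H]2[C@@H]1[C@H](O[Si](CC)(CC)CC)C(=O)[C@@H](C)CCC[C@@](C)(O[Si](CC)(CC)CC)[C@H]2OC(=O)C(C)C.[O-]S(=O)(=O)C(F)(F)F | intermediate
29 | 5-(2-methylpropanoyloxy)-9-oxo-4,8-bis(triethylsilyloxy)germacr-11(13)-en-12,6-olide | C=C1C(=O)O[C@@H]2[C@@H]1[C@H](O[Si](CC)(CC)CC)C(=O)[C@@H](C)CCC[C@@](C)(O[Si](CC)(CC)CC)[C@H]2OC(=O)C(C)C | intermediate
30 | (4R,5S,6R,7S,8S,10S)-4,8-dihydroxy-5-(2-methylpropanoyloxy)-9-oxogermacr-11(13)-en-12,6-olide | C=C1C(=O)O[C@@H]2[C@@H]1[C@H](O)C(=O)[C@@H](C)CCC[C@@](C)(O)[C@H]2OC(=O)C(C)C | target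

**Totals**
Total step count: 17. Longest linear sequence: 16 (steps 1–6 and 8–17; step 7 is a one-step branch).

**Steps most likely to fail**

1. Step 13. Intermolecular ketyl coupling and reductive loss of the C4 silyloxy group from the C5 ketyl may outrun the slow ten-membered ring closure, and facial control at C5 and C6 may be incomplete.

2. Step 16. Premature loss of trimethylamine from the ammonium salt would expose the new acrylate to ozone, and over-oxidation may occur in the one-pot sequence. The fallback sets out from 25 and comes back at 29; it replaces ozonolysis by glycol cleavage. Dihydroxylation of the only olefin (OsO4 cat., N-methylmorpholine N-oxide, acetone/H2O) would give the diol F1; NaIO4 (THF/H2O) cleaves it to the amino ketone F2; MeI (CH2Cl2) gives the ammonium iodide F3; aqueous NaHCO3 then eliminates trimethylamine to give 29.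

3. Step 14. The C5 alkoxide formed by the first equivalent of base may take the neighbouring triethylsilyl group from O4 (1,4-silyl migration) or attack the lactone, and C-alkylation of the enolate may be incomplete. The fallback sets out from 22 and comes back at 24; it avoids strong base. Condensation with tert-butoxybis(dimethylamino)methane (Bredereck's reagent, toluene, 70 °C) would give the enaminolactone F4 (the C5 hydroxyl is recovered on aqueous work-up). Reduction with NaBH(OAc)3 and AcOH in CH2Cl2 then gives the Mannich base 24; the epimerisable C11 centre should settle trans to C8, and either C11 epimer converges at 29.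

**Further compounds**
F1 | step 16 | 9-hydroxy-9-(hydroxymethyl) diol of 25 (C9 unassigned) | CN(C)C[C@H]1C(=O)O[C@@H]2[C@@H]1[C@H](O[Si](CC)(CC)CC)C(O)(CO)[C@@H](C)CCC[C@@](C)(O[Si](CC)(CC)CC)[C@H]2OC(=O)C(C)C
F2 | step 16 | (11S)-13-(dimethylamino)-5-(2-methylpropanoyloxy)-9-oxo-4,8-bis(triethylsilyloxy)germacran-12,6-olide | CN(C)C[C@H]1C(=O)O[C@@H]2[C@@H]1[C@H](O[Si](CC)(CC)CC)C(=O)[C@@H](C)CCC[C@@](C)(O[Si](CC)(CC)CC)[C@H]2OC(=O)C(C)C
F3 | step 16 | N-methyl ammonium iodide of F2 | C[N+](C)(C)C[C@H]1C(=O)O[C@@H]2[C@@H]1[C@H](O[Si](CC)(CC)CC)C(=O)[C@@H](C)CCC[C@@](C)(O[Si](CC)(CC)CC)[C@H]2OC(=O)C(C)C.[I-]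
F4 | step 14 | (11E)-13-(dimethylamino)-5-hydroxy-9-methylidene-4,8-bis(triethylsilyloxy)germacr-11(13)-en-12,6-olide | CN(C)/C=C1/C(=O)O[C@@H]2[C@@H]1[C@H](O[Si](CC)(CC)CC)C(=C)[C@@H](C)CCC[C@@](C)(O[Si](CC)(CC)CC)[C@H]2O
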